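## Retrosynthetic overview

1. The target is two (1S,4R)-8-hydroxycalamenene units joined C7–C5′. The last skeletal disconnection is this aryl–aryl bond (Suzuki–Miyaura), giving fragment A (5-chloro-7-iodo methyl ether) and fragment B (C5 boronate methyl ether).
2. In each fragment the C1 methyl comes from SN1 methylation (AlMe3) of a 1-tetralol, trans to the C4 isopropyl group; the tetralol comes from a 1-tetralone.
3. Each tetralone ring is closed by Friedel–Crafts acylation at C8a of a 4-aryl-5-methylhexanoic acid whose para position (C5) carries a halogen. Br in B later becomes boron; Cl in A is an inert block that also steers iodination to C7.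
4. Both acids come by halogenation and Arndt–Eistert homologation from one (3R)-3-aryl-4-methylpentanoic acid, made by Rh/(R)-BINAP conjugate addition of an arylboronate (m-cresol, O-methylation, Ir C–H borylation) to an ester of 4-methylpent-2-enoic acid.
5. Ring order: the aromatic rings are bought (m-cresol); the saturated rings of B and A are closed in parallel; then the biaryl bond, dechlorination and O-demethylation.

Assumption: the target SMILES fixes four stereocentres but not the sense of the hindered biaryl axis, so the axis is left undefined and any atropisomers from step 17 are separated at the end.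
Locants follow tetralin (calamenene) numbering: C1 = CH(CH3), C4 = CH(i-Pr), C6 = aryl CH3, C8 = oxygen; primed locants belong to the half joined through C5′.

## Route

Step 1
Reactants: 1 3-methylphenol (m-cresol)
Product: 2 3-methylanisole
Conditions: MeI (1.3 equiv), K2CO3 (2 equiv), acetone, reflux
Reagents that add atoms: iodomethane, CI
Why: Williamson ether synthesis; the phenol is masked as a methyl ether that survives the organometallic and Lewis-acid steps.

Step 2
Reactants: 2 3-methylanisole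
Product: 3 2-(3-methoxy-5-methylphenyl)-4,4,5,5-tetramethyl-1,3,2-dioxaborolane
Conditions: [Ir(OMe)(cod)]2 (1 mol %), 4,4′-di-tert-butyl-2,2′-bipyridine (2 mol %), B2pin2 (0.55 equiv), hexane, 60 °C
Reagents that add atoms: bis(pinacolato)diboron, CC1(C)OB(OC1(C)C)B1OC(C)(C)C(C)(C)O1
Why: Iridium-catalysed aromatic C–H borylation is sterically controlled and takes the only ring C–H without an ortho neighbour, meta to both OMe and CH3 (the future C4a).

Step 3
Reactants: 4 (E)-4-methylpent-2-enoic acid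
Product: 5 propan-2-yl (E)-4-methylpent-2-enoate
Conditions: i-PrOH (excess), H2SO4 (cat.), toluene, reflux, Dean–Stark
Reagents that add atoms: propan-2-ol, CC(C)O
Why: Fischer esterification; bulky enoate esters give the best selectivity in the conjugate addition that follows.

Step 4
Reactants: 3 2-(3-methoxy-5-methylphenyl)-4,4,5,5-tetramethyl-1,3,2-dioxaborolane (1.3 equiv); 5 propan-2-yl (E)-4-methylpent-2-enoate
Product: 7 (3R)-3-(3-methoxy-5-methylphenyl)-4-methylpentanoic acid, via isopropyl ester 6 (not isolated)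
Conditions: [Rh(OH)((R)-BINAP)]2 (3 mol % Rh), KOH (0.1 equiv), 1,4-dioxane/H2O 10:1, 80 °C; then LiOH·H2O (3 equiv), MeOH/H2O, 60 °C; aq. HCl
Reagents that add atoms: lithium hydroxide, [Li+].[OH-]
Why: Hayashi–Miyaura asymmetric conjugate addition, in which the (R)-BINAP–Rh–aryl species adds to the Si face of C3 of the E-enoate (the same facial sense that gives (R)-3-phenylcyclohexanone from cyclohexenone) and so sets the future C4 as R, followed by saponification in the same pot.

Step 5
Reactants: 7 (3R)-3-(3-methoxy-5-methylphenyl)-4-methylpentanoic acid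
Product: 8 (3R)-3-(2-bromo-5-methoxy-3-methylphenyl)-4-methylpentanoic acid
Conditions: NBS (1.05 equiv), MeCN, 0 → 25 °C
Reagents that add atoms: N-bromosuccinimide, O=C1CCC(=O)N1Br
Why: Electrophilic aromatic bromination; NBS in MeCN brominates anisoles para to OMe, which places Br on the future C5 where it blocks para-cyclisation, holds the isopropyl group axial and later becomes the boron handle.

Step 6
Reactants: 8 (3R)-3-(2-bromo-5-methoxy-3-methylphenyl)-4-methylpentanoic acid
Product: 12 (4R)-4-(2-bromo-5-methoxy-3-methylphenyl)-5-methylhexanoic acid, via acid chloride 9 (not isolated), via diazoketone 10 (not isolated), via ketene 11 (not isolated)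
Conditions: (COCl)2, DMF (cat.), CH2Cl2, 0 → 25 °C; then CH2N2, Et3N, Et2O, 0 °C; then PhCO2Ag (10 mol %), Et3N, 1,4-dioxane/H2O, 25 → 60 °C
Reagents that add atoms: diazomethane, C=[N+]=[N-]; water, O
Why: Arndt–Eistert homologation (Wolff rearrangement) inserts the one carbon that becomes C1; the migrating CH2 group is not stereogenic, so the benzylic centre is untouched.

Step 7
Reactants: 12 (4R)-4-(2-bromo-5-methoxy-3-methylphenyl)-5-methylhexanoic acid
Product: 13 (4R)-5-bromo-8-methoxy-6-methyl-4-(propan-2-yl)-3,4-dihydronaphthalen-1(2H)-one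
Conditions: P2O5 in MeSO3H (1:10 w/w, Eaton's reagent), 25 °C
Reagents that add atoms: none
Why: Intramolecular Friedel–Crafts acylation; with C5 blocked the acylium ion can close only onto C8a (ortho to OMe, para to CH3), giving the six-membered ketone without touching C4.

Step 8
Reactants: 13 (4R)-5-bromo-8-methoxy-6-methyl-4-(propan-2-yl)-3,4-dihydronaphthalen-1(2H)-one
Product: 14 (1RS,4R)-5-bromo-8-methoxy-6-methyl-4-(propan-2-yl)-1,2,3,4-tetrahydronaphthalen-1-ol
Conditions: NaBH4 (1.5 equiv), MeOH/THF, 0 → 25 °C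
Reagents that add atoms: none
Why: Hydride reduction of the aryl ketone; the C1 configuration is irrelevant because the next step passes through a planar cation.

Step 9
Reactants: 14 (1RS,4R)-5-bromo-8-methoxy-6-methyl-4-(propan-2-yl)-1,2,3,4-tetrahydronaphthalen-1-ol
Product: 16 (1S,4R)-5-bromo-8-methoxy-1,6-dimethyl-4-(propan-2-yl)-1,2,3,4-tetrahydronaphthalene, via dimethylaluminium alkoxide 15 (not isolated)
Conditions: AlMe3 (4 equiv, 2 M in toluene), CH2Cl2, −78 → 25 °C; then aq. HCl
Reagents that add atoms: trimethylaluminium, C[Al](C)C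
Why: SN1 methylation in which the aluminium alkoxide ionises to the o-methoxy-stabilised benzylic cation (both epimers of 14 converge), the peri bromine holds the C4 isopropyl group pseudoaxial, and methyl is delivered axially to the opposite face, setting C1 as S, trans to the isopropyl group.

Step 10
Reactants: 16 (1S,4R)-5-bromo-8-methoxy-1,6-dimethyl-4-(propan-2-yl)-1,2,3,4-tetrahydronaphthalene
Product: 18 2-[(1S,4R)-8-methoxy-1,6-dimethyl-4-(propan-2-yl)-1,2,3,4-tetrahydronaphthalen-5-yl]-4,4,5,5-tetramethyl-1,3,2-dioxaborolane (fragment B), via aryllithium 17 (not isolated)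
Conditions: n-BuLi (1.1 equiv), THF, −78 °C; then i-PrOBpin (1.5 equiv), −78 → 25 °C; then H2O
Reagents that add atoms: 2-isopropoxy-4,4,5,5-tetramethyl-1,3,2-dioxaborolane, CC(C)OB1OC(C)(C)C(C)(C)O1
Why: Bromine–lithium exchange followed by borylation turns the blocking bromine into the nucleophilic coupling handle at C5 without affecting either benzylic stereocentre.

Step 11
Reactants: 7 (3R)-3-(3-methoxy-5-methylphenyl)-4-methylpentanoic acid
Product: 19 (3R)-3-(2-chloro-5-methoxy-3-methylphenyl)-4-methylpentanoic acid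
Conditions: NCS (1.05 equiv), (CF3)2CHOH, 25 °C
Reagents that add atoms: N-chlorosuccinimide, O=C1CCC(=O)N1Cl
Why: Electrophilic aromatic chlorination para to OMe; chlorine is chosen for fragment A because it must survive the later aryl iodide coupling.

Step 12
Reactants: 19 (3R)-3-(2-chloro-5-methoxy-3-methylphenyl)-4-methylpentanoic acid
Product: 23 (4R)-4-(2-chloro-5-methoxy-3-methylphenyl)-5-methylhexanoic acid, via acid chloride 20 (not isolated), via diazoketone 21 (not isolated), via ketene 22 (not isolated)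
Conditions: (COCl)2, DMF (cat.), CH2Cl2, 0 → 25 °C; then CH2N2, Et3N, Et2O, 0 °C; then PhCO2Ag (10 mol %), Et3N, 1,4-dioxane/H2O, 25 → 60 °C
Reagents that add atoms: diazomethane, C=[N+]=[N-]; water, O
Why: Arndt–Eistert homologation (Wolff rearrangement), as in step 6, with the stereocentre untouched.

Step 13
Reactants: 23 (4R)-4-(2-chloro-5-methoxy-3-methylphenyl)-5-methylhexanoic acid
Product: 24 (4R)-5-chloro-8-methoxy-6-methyl-4-(propan-2-yl)-3,4-dihydronaphthalen-1(2H)-one
Conditions: P2O5 in MeSO3H (1:10 w/w, Eaton's reagent), 25 °C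
Reagents that add atoms: none
Why: Intramolecular Friedel–Crafts acylation, directed to C8a by the chlorine block at C5.

Step 14
Reactants: 24 (4R)-5-chloro-8-methoxy-6-methyl-4-(propan-2-yl)-3,4-dihydronaphthalen-1(2H)-one
Product: 25 (1RS,4R)-5-chloro-8-methoxy-6-methyl-4-(propan-2-yl)-1,2,3,4-tetrahydronaphthalen-1-ol
Conditions: NaBH4 (1.5 equiv), MeOH/THF, 0 → 25 °C
Reagents that add atoms: none
Why: Hydride reduction; both C1 epimers are carried on because they converge in step 15.

Step 15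
Reactants: 25 (1RS,4R)-5-chloro-8-methoxy-6-methyl-4-(propan-2-yl)-1,2,3,4-tetrahydronaphthalen-1-ol
Product: 27 (1S,4R)-5-chloro-8-methoxy-1,6-dimethyl-4-(propan-2-yl)-1,2,3,4-tetrahydronaphthalene, via dimethylaluminium alkoxide 26 (not isolated)
Conditions: AlMe3 (4 equiv, 2 M in toluene), CH2Cl2, −78 → 25 °C; then aq. HCl
Reagents that add atoms: trimethylaluminium, C[Al](C)C
Why: SN1 methylation through the o-methoxy-stabilised benzylic cation; the peri chlorine keeps the isopropyl group pseudoaxial, so methyl adds axially anti to it and sets C1 as S (trans).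

Step 16
Reactants: 27 (1S,4R)-5-chloro-8-methoxy-1,6-dimethyl-4-(propan-2-yl)-1,2,3,4-tetrahydronaphthalene
Product: 28 (1S,4R)-5-chloro-7-iodo-8-methoxy-1,6-dimethyl-4-(propan-2-yl)-1,2,3,4-tetrahydronaphthalene (fragment A)
Conditions: NIS (1.1 equiv), CF3CO2H (0.3 equiv), MeCN, 25 °C
Reagents that add atoms: N-iodosuccinimide, O=C1CCC(=O)N1I
Why: Electrophilic aromatic iodination; C7 is the only ring C–H left and is ortho to OMe, so the regiochemistry is fixed.

Step 17
Reactants: 28 (1S,4R)-5-chloro-7-iodo-8-methoxy-1,6-dimethyl-4-(propan-2-yl)-1,2,3,4-tetrahydronaphthalene; 18 2-[(1S,4R)-8-methoxy-1,6-dimethyl-4-(propan-2-yl)-1,2,3,4-tetrahydronaphthalen-5-yl]-4,4,5,5-tetramethyl-1,3,2-dioxaborolane (1.3 equiv)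
Product: 29 (1S,4R,1′S,4′R)-5-chloro-8,8′-dimethoxy-1,6,1′,6′-tetramethyl-4,4′-di(propan-2-yl)-1,2,3,4,1′,2′,3′,4′-octahydro-7,5′-binaphthalene
Conditions: Pd(OAc)2 (5 mol %), SPhos (10 mol %), K3PO4 (3 equiv), toluene/H2O 10:1, 100 °C
Reagents that add atoms: none
Why: Suzuki–Miyaura cross-coupling forms the C7–C5′ bond; the aryl iodide undergoes oxidative addition far faster than the hindered aryl chloride, the bulky biarylphosphine allows the tetra-ortho-substituted reductive elimination, and no sp3 stereocentre is involved.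

Step 18
Reactants: 29 (1S,4R,1′S,4′R)-5-chloro-8,8′-dimethoxy-1,6,1′,6′-tetramethyl-4,4′-di(propan-2-yl)-1,2,3,4,1′,2′,3′,4′-octahydro-7,5′-binaphthalene
Product: 30 (1S,4R,1′S,4′R)-8,8′-dimethoxy-1,6,1′,6′-tetramethyl-4,4′-di(propan-2-yl)-1,2,3,4,1′,2′,3′,4′-octahydro-7,5′-binaphthalene
Conditions: [PdCl(η3-C3H5)(IPr)] (3 mol %; IPr = 1,3-bis(2,6-diisopropylphenyl)imidazol-2-ylidene), NaOt-Bu (1.5 equiv), i-PrOH, 60 °C
Reagents that add atoms: none
Why: Palladium-catalysed transfer hydrodechlorination with isopropoxide as the hydride source removes the blocking chlorine from the hindered C5 position without touching the ethers or stereocentres.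

Step 19
Reactants: 30 (1S,4R,1′S,4′R)-8,8′-dimethoxy-1,6,1′,6′-tetramethyl-4,4′-di(propan-2-yl)-1,2,3,4,1′,2′,3′,4′-octahydro-7,5′-binaphthalene
Product: 32 (1S,4R,1′S,4′R)-1,6,1′,6′-tetramethyl-4,4′-di(propan-2-yl)-1,2,3,4,1′,2′,3′,4′-octahydro-7,5′-binaphthalene-8,8′-diol (CNP0145304.1), via bis(dibromoboryl) ether 31 (not isolated)
Conditions: BBr3 (6 equiv), CH2Cl2, −78 → 25 °C; then H2O, 0 °C
Reagents that add atoms: none
Why: Lewis-acid cleavage of both aryl methyl ethers (bromide attacks the O-methyl carbon), releasing the two phenols with all four stereocentres unchanged.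

## Compound list

1 | 3-methylphenol (m-cresol) | Cc1cccc(O)c1 | starting material
2 | 3-methylanisole | COc1cccc(C)c1 | intermediate
3 | 2-(3-methoxy-5-methylphenyl)-4,4,5,5-tetramethyl-1,3,2-dioxaborolane | COc1cc(C)cc(c1)B1OC(C)(C)C(C)(C)O1 | intermediate
4 | (E)-4-methylpent-2-enoic acid | CC(C)/C=C/C(=O)O | starting material
5 | propan-2-yl (E)-4-methylpent-2-enoate | CC(C)/C=C/C(=O)OC(C)C | intermediate
6 | propan-2-yl (3R)-3-(3-methoxy-5-methylphenyl)-4-methylpentanoate (not isolated) | COc1cc(C)cc(c1)[C@H](CC(=O)OC(C)C)C(C)C | intermediate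
7 | (3R)-3-(3-methoxy-5-methylphenyl)-4-methylpentanoic acid | COc1cc(C)cc(c1)[C@H](CC(=O)O)C(C)C | intermediate
8 | (3R)-3-(2-bromo-5-methoxy-3-methylphenyl)-4-methylpentanoic acid | COc1cc(C)c(Br)c(c1)[C@H](CC(=O)O)C(C)C | intermediate
9 | (3R)-3-(2-bromo-5-methoxy-3-methylphenyl)-4-methylpentanoyl chloride (not isolated) | COc1cc(C)c(Br)c(c1)[C@H](CC(=O)Cl)C(C)C | intermediate
10 | (4R)-4-(2-bromo-5-methoxy-3-methylphenyl)-1-diazo-5-methylhexan-2-one (not isolated) | COc1cc(C)c(Br)c(c1)[C@H](CC(=O)C=[N+]=[N-])C(C)C | intermediate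
11 | (4R)-4-(2-bromo-5-methoxy-3-methylphenyl)-5-methylhex-1-en-1-one, the ketene (not isolated) | COc1cc(C)c(Br)c(c1)[C@H](CC=C=O)C(C)C | intermediate
12 | (4R)-4-(2-bromo-5-methoxy-3-methylphenyl)-5-methylhexanoic acid | COc1cc(C)c(Br)c(c1)[C@H](CCC(=O)O)C(C)C | intermediate
13 | (4R)-5-bromo-8-methoxy-6-methyl-4-(propan-2-yl)-3,4-dihydronaphthalen-1(2H)-one | Cc1c(Br)c2c(c(OC)c1)C(=O)CC[C@@H]2C(C)C | intermediate
14 | (1RS,4R)-5-bromo-8-methoxy-6-methyl-4-(propan-2-yl)-1,2,3,4-tetrahydronaphthalen-1-ol (both C1 epimers) | Cc1c(Br)c2c(c(OC)c1)C(O)CC[C@@H]2C(C)C | intermediate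
15 | dimethylaluminium alkoxide of 14 (not isolated) | Cc1c(Br)c2c(c(OC)c1)C(O[Al](C)C)CC[C@@H]2C(C)C | intermediate
16 | (1S,4R)-5-bromo-8-methoxy-1,6-dimethyl-4-(propan-2-yl)-1,2,3,4-tetrahydronaphthalene | Cc1c(Br)c2c(c(OC)c1)[C@@H](C)CC[C@@H]2C(C)C | intermediate
17 | [(1S,4R)-8-methoxy-1,6-dimethyl-4-(propan-2-yl)-1,2,3,4-tetrahydronaphthalen-5-yl]lithium (not isolated) | Cc1c([Li])c2c(c(OC)c1)[C@@H](C)CC[C@@H]2C(C)C | intermediate
18 | 2-[(1S,4R)-8-methoxy-1,6-dimethyl-4-(propan-2-yl)-1,2,3,4-tetrahydronaphthalen-5-yl]-4,4,5,5-tetramethyl-1,3,2-dioxaborolane (fragment B) | Cc1c(B3OC(C)(C)C(C)(C)O3)c2c(c(OC)c1)[C@@H](C)CC[C@@H]2C(C)C | intermediate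
19 | (3R)-3-(2-chloro-5-methoxy-3-methylphenyl)-4-methylpentanoic acid | COc1cc(C)c(Cl)c(c1)[C@H](CC(=O)O)C(C)C | intermediate
20 | (3R)-3-(2-chloro-5-methoxy-3-methylphenyl)-4-methylpentanoyl chloride (not isolated) | COc1cc(C)c(Cl)c(c1)[C@H](CC(=O)Cl)C(C)C | intermediate
21 | (4R)-4-(2-chloro-5-methoxy-3-methylphenyl)-1-diazo-5-methylhexan-2-one (not isolated) | COc1cc(C)c(Cl)c(c1)[C@H](CC(=O)C=[N+]=[N-])C(C)C | intermediate
22 | (4R)-4-(2-chloro-5-methoxy-3-methylphenyl)-5-methylhex-1-en-1-one, the ketene (not isolated) | COc1cc(C)c(Cl)c(c1)[C@H](CC=C=O)C(C)C | intermediate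
23 | (4R)-4-(2-chloro-5-methoxy-3-methylphenyl)-5-methylhexanoic acid | COc1cc(C)c(Cl)c(c1)[C@H](CCC(=O)O)C(C)C | intermediate
24 | (4R)-5-chloro-8-methoxy-6-methyl-4-(propan-2-yl)-3,4-dihydronaphthalen-1(2H)-one | Cc1c(Cl)c2c(c(OC)c1)C(=O)CC[C@@H]2C(C)C | intermediate
25 | (1RS,4R)-5-chloro-8-methoxy-6-methyl-4-(propan-2-yl)-1,2,3,4-tetrahydronaphthalen-1-ol (both C1 epimers) | Cc1c(Cl)c2c(c(OC)c1)C(O)CC[C@@H]2C(C)C | intermediate
26 | dimethylaluminium alkoxide of 25 (not isolated) | Cc1c(Cl)c2c(c(OC)c1)C(O[Al](C)C)CC[C@@H]2C(C)C | intermediate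
27 | (1S,4R)-5-chloro-8-methoxy-1,6-dimethyl-4-(propan-2-yl)-1,2,3,4-tetrahydronaphthalene | Cc1c(Cl)c2c(c(OC)c1)[C@@H](C)CC[C@@H]2C(C)C | intermediate
28 | (1S,4R)-5-chloro-7-iodo-8-methoxy-1,6-dimethyl-4-(propan-2-yl)-1,2,3,4-tetrahydronaphthalene (fragment A) | Cc1c(Cl)c2c(c(OC)c1I)[C@@H](C)CC[C@@H]2C(C)C | intermediate
29 | (1S,4R,1′S,4′R)-5-chloro-8,8′-dimethoxy-1,6,1′,6′-tetramethyl-4,4′-di(propan-2-yl)-1,2,3,4,1′,2′,3′,4′-octahydro-7,5′-binaphthalene | Cc1c(Cl)c2c(c(OC)c1-c1c(C)cc(OC)c3c1[C@@H](C(C)C)CC[C@@H]3C)[C@@H](C)CC[C@@H]2C(C)C | intermediate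
30 | (1S,4R,1′S,4′R)-8,8′-dimethoxy-1,6,1′,6′-tetramethyl-4,4′-di(propan-2-yl)-1,2,3,4,1′,2′,3′,4′-octahydro-7,5′-binaphthalene | Cc1cc2c(c(OC)c1-c1c(C)cc(OC)c3c1[C@@H](C(C)C)CC[C@@H]3C)[C@@H](C)CC[C@@H]2C(C)C | intermediate
31 | 8,8′-bis(dibromoboryloxy) derivative of the biaryl (not isolated) | Cc1cc2c(c(OB(Br)Br)c1-c1c(C)cc(OB(Br)Br)c3c1[C@@H](C(C)C)CC[C@@H]3C)[C@@H](C)CC[C@@H]2C(C)C | intermediate
32 | (1S,4R,1′S,4′R)-1,6,1′,6′-tetramethyl-4,4′-di(propan-2-yl)-1,2,3,4,1′,2′,3′,4′-octahydro-7,5′-binaphthalene-8,8′-diol (CNP0145304.1) | Cc1cc2c(c(O)c1-c1c(C)cc(O)c3c1[C@@H](C(C)C)CC[C@@H]3C)[C@@H](C)CC[C@@H]2C(C)C | target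

## Step count

Total step count: 19.
Longest linear sequence: 12 steps (1, 2, 4, 5–10, 17, 18, 19; the path through 11–16 is equally long).

## Steps most likely to fail, with fallbacks

Step 9 (C1 methylation). The benzylic cation can lose a proton from C2 to give the 1,2-dihydronaphthalene instead of accepting methyl, and the facial selectivity depends on the pseudoaxial isopropyl group. The fallback replaces ionisation by an anionic o-quinone methide addition and sets out from ketone 13. BCl3 (CH2Cl2, −78 → 0 °C) removes only the peri O-methyl group, by chelation to the ketone, giving the hydroxy ketone F1. NaBH4 in MeOH gives the diol F2. Boc2O with K2CO3 in acetone acylates only the phenol, giving the tert-butyl carbonate F3. MeMgBr (3 equiv, Et2O, −78 → 25 °C) deprotonates the benzylic alcohol, the Boc group migrates to that oxygen, and loss of tert-butyl carbonate gives the o-quinone methide F4 (not isolated). A second MeMgBr adds 1,4 at C1, anti to the pseudoaxial isopropyl group, to give the phenol F5. MeI/K2CO3 in acetone then returns to compound 16.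

Step 11 (chlorination). Chlorination is less para-selective than the bromination of step 5, and C7 or C8a isomers would be hard to remove and would misdirect the ring closure. The fallback installs chlorine before the side chain and sets out from compound 1. SO2Cl2 (CH2Cl2, 0 °C) gives crystalline 4-chloro-3-methylphenol F6, which is recrystallised to isomeric purity. MeI/K2CO3 gives 4-chloro-3-methylanisole F7. Lithium 2,2,6,6-tetramethylpiperidide, with i-PrOBpin present in the flask (THF, −78 °C), removes the most acidic ring proton, ortho to chlorine, and gives the boronate F8. Under the conditions of step 4, F8 and ester 5 give the isopropyl ester F9 (not isolated), and saponification returns to compound 19.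

Step 17 (biaryl coupling). The new bond is flanked by four ortho substituents, so transmetalation of the hindered boronate 18 is slow and protodeboronation can win. The fallback is a base-free Negishi coupling that bypasses the boronate and sets out from bromide 16. n-BuLi (THF, −78 °C) gives aryllithium 17, and ZnCl2 converts it into the arylzinc chloride F10. F10 is coupled with iodide 28 using Pd2(dba)3/RuPhos in THF/NMP at 70 °C, and the route is rejoined at compound 29.

## Further compounds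

F1 | step 9 | (4R)-5-bromo-8-hydroxy-6-methyl-4-(propan-2-yl)-3,4-dihydronaphthalen-1(2H)-one | Cc1c(Br)c2c(c(O)c1)C(=O)CC[C@@H]2C(C)C
F2 | step 9 | (1RS,4R)-5-bromo-6-methyl-4-(propan-2-yl)-1,2,3,4-tetrahydronaphthalene-1,8-diol | Cc1c(Br)c2c(c(O)c1)C(O)CC[C@@H]2C(C)C
F3 | step 9 | tert-butyl [(1RS,4R)-5-bromo-1-hydroxy-6-methyl-4-(propan-2-yl)-1,2,3,4-tetrahydronaphthalen-8-yl] carbonate | Cc1c(Br)c2c(c(OC(=O)OC(C)(C)C)c1)C(O)CC[C@@H]2C(C)C
F4 | step 9 | o-quinone methide, (5R)-4-bromo-3-methyl-5-(propan-2-yl)-6,7-dihydronaphthalen-1(5H)-one (numbered from the carbonyl; not isolated) | O=C1C=C(C)C(Br)=C2[C@@H](C(C)C)CCC=C12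
F5 | step 9 | (1S,4R)-5-bromo-1,6-dimethyl-4-(propan-2-yl)-1,2,3,4-tetrahydronaphthalen-8-ol | Cc1c(Br)c2c(c(O)c1)[C@@H](C)CC[C@@H]2C(C)C
F6 | step 11 | 4-chloro-3-methylphenol | Cc1cc(O)ccc1Cl
F7 | step 11 | 4-chloro-3-methylanisole | COc1ccc(Cl)c(C)c1
F8 | step 11 | 2-(2-chloro-5-methoxy-3-methylphenyl)-4,4,5,5-tetramethyl-1,3,2-dioxaborolane | COc1cc(C)c(Cl)c(c1)B1OC(C)(C)C(C)(C)O1
F9 | step 11 | propan-2-yl (3R)-3-(2-chloro-5-methoxy-3-methylphenyl)-4-methylpentanoate (not isolated) | COc1cc(C)c(Cl)c(c1)[C@H](CC(=O)OC(C)C)C(C)C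
F10 | step 17 | [(1S,4R)-8-methoxy-1,6-dimethyl-4-(propan-2-yl)-1,2,3,4-tetrahydronaphthalen-5-yl]zinc chloride | Cc1c([Zn]Cl)c2c(c(OC)c1)[C@@H](C)CC[C@@H]2C(C)C
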